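## Retrosynthetic overview

1. C6–C7 bond: Sonogashira coupling of the (R)-hydroxy ring triflate 9 with the complete C21 polyene ynal 12, as the last step.
2. 12 comes from the symmetric C20 dialdehyde crocetindial 10 by turning one CHO into C≡CH (one-carbon mono-homologation).
3. 9 comes from ketone 6 by enol triflation; 6 comes from the meso all-cis ketone 4 by enantiotopos-selective deprotonation and C-methylation. This key step creates the only stereocentre.
4. 4 comes from 2,6-dimethylhydroquinone 1 by arene hydrogenation, mono-silylation and oxidation. The single ring is the benzene ring of 1; no ring-forming step is needed.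

Assumption: the (S,S)-lithium amide is taken to remove the α-H at the (2R) carbon of 4, by analogy with 4-substituted cyclohexanones; if the sense proves opposite, the (R,R)-amide is used.
Assumption: crocetindial 10 is purchased as the all-E isomer.

## Route

Step 1
Reactants: 1 2,6-dimethylbenzene-1,4-diol (2,6-dimethylhydroquinone)
Product: 2 all-cis-2,6-dimethylcyclohexane-1,4-diol (meso; both OH and both CH3 on one face)
Conditions: H2 (50 bar), 5% Rh/Al2O3, i-PrOH, 50 °C; recrystallise
Reagents that add atoms: none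
Why: Heterogeneous arene hydrogenation over rhodium delivers all six H to one face with little C–O hydrogenolysis, giving the all-cis meso diol; only the cis relation of the C4–O to the two methyls has to be pure, and minor isomers are removed here.

Step 2
Reactants: 2 all-cis-2,6-dimethylcyclohexane-1,4-diol
Product: 3 all-cis-4-[(tert-butyldimethylsilyl)oxy]-2,6-dimethylcyclohexan-1-ol
Conditions: TBSCl (1.05 equiv), imidazole, DMF, 0 °C
Reagents that add atoms: tert-butyldimethylsilyl chloride, C[Si](C)(Cl)C(C)(C)C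
Why: Selective silylation: the C4–OH is equatorial and flanked by CH2 groups, whereas the C1–OH is axial between two methyl-bearing carbons and stays free.

Step 3
Reactants: 3 all-cis-4-[(tert-butyldimethylsilyl)oxy]-2,6-dimethylcyclohexan-1-ol
Product: 4 all-cis-4-[(tert-butyldimethylsilyl)oxy]-2,6-dimethylcyclohexan-1-one (meso; α-carbons 2R and 6S)
Conditions: Dess–Martin periodinane, CH2Cl2, rt
Reagents that add atoms: none
Why: Dess–Martin oxidation handles the hindered axial alcohol; the cis-diequatorial methyls are also the thermodynamic arrangement, so the meso ketone is not at risk of epimerisation.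

Step 4 (key step)
Reactants: 4 all-cis-4-[(tert-butyldimethylsilyl)oxy]-2,6-dimethylcyclohexan-1-one
Product: 6 (4R,6S)-4-[(tert-butyldimethylsilyl)oxy]-2,2,6-trimethylcyclohexan-1-one, via lithium enolate 5 (not isolated)
Conditions: (S,S)-bis(1-phenylethyl)amine, n-BuLi, LiCl, THF, −78 °C; then MeI (5 equiv), DMPU, −78 → −30 °C
Reagents that add atoms: iodomethane, CI
Why: Asymmetric deprotonation of a meso ketone by a chiral lithium amide (Simpkins–Koga type) removes one of the two enantiotopic axial α-H atoms. Enolate C-methylation turns that carbon into CMe2, which makes C4 a stereocentre of R configuration without any bond to C4 being touched; about 85–90% ee is expected.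

Step 5
Reactants: 6 (4R,6S)-4-[(tert-butyldimethylsilyl)oxy]-2,2,6-trimethylcyclohexan-1-one
Product: 9 (R)-4-hydroxy-2,6,6-trimethylcyclohex-1-en-1-yl trifluoromethanesulfonate, via potassium enolate 7 (not isolated), via silyl ether triflate 8 (not isolated)
Conditions: KN(SiMe3)2, THF, −78 → 0 °C; PhNTf2, −78 °C → rt; then 1.25 M HCl in MeOH, rt
Reagents that add atoms: N-phenyl-bis(trifluoromethanesulfonimide), FC(F)(F)S(=O)(=O)N(c1ccccc1)S(=O)(=O)C(F)(F)F
Why: Enol triflate formation: the ketone has a single α-H (C6), so only one enolate can form and O-triflation gives the tetrasubstituted vinyl triflate. The C6 stereocentre is erased and C4 is untouched; acidic methanolysis then removes the silyl group while the vinyl triflate is acid-stable.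

Step 6
Reactants: 10 crocetindial, (2E,4E,6E,8E,10E,12E,14E)-2,6,11,15-tetramethylhexadeca-2,4,6,8,10,12,14-heptaenedial
Product: 12 (2E,4E,6E,8E,10E,12E,14E)-2,6,11,15-tetramethylheptadeca-2,4,6,8,10,12,14-heptaen-16-ynal, via lithium alkoxide adduct 11 (not isolated)
Conditions: Me3SiCHN2 (0.6 equiv), LiN(i-Pr)2, THF, −78 °C; then 10, −78 → 0 °C, dark; recover and recycle 10
Reagents that add atoms: (trimethylsilyl)diazomethane, C[Si](C)(C)C=[N+]=[N-]
Why: Colvin rearrangement: the lithiated diazomethane adds 1,2 to one CHO, then Peterson-type loss of LiOSiMe3, loss of N2 and a 1,2-H shift give the enyne. A sub-stoichiometric charge against the symmetric dialdehyde favours the mono product, and the aprotic conditions avoid alcohol addition to the conjugated aldehyde; the seven E double bonds are not involved.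

Step 7
Reactants: 9 (R)-4-hydroxy-2,6,6-trimethylcyclohex-1-en-1-yl trifluoromethanesulfonate; 12 (2E,4E,6E,8E,10E,12E,14E)-2,6,11,15-tetramethylheptadeca-2,4,6,8,10,12,14-heptaen-16-ynal
Product: 13 (2E,4E,6E,8E,10E,12E,14E)-17-[(4R)-4-hydroxy-2,6,6-trimethylcyclohex-1-en-1-yl]-2,6,11,15-tetramethylheptadeca-2,4,6,8,10,12,14-heptaen-16-ynal (target)
Conditions: Pd(PPh3)4 (5 mol %), CuI (10 mol %), Et3N, DMF, 40 °C, degassed, dark
Reagents that add atoms: none
Why: Sonogashira coupling of a vinyl triflate with a terminal alkyne forms the C6–C7 bond; free OH and CHO are tolerated, a tertiary amine avoids condensation with the aldehyde, and no stereocentre or double bond is altered.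

## Compound list

1 | 2,6-dimethylbenzene-1,4-diol (2,6-dimethylhydroquinone) | Cc1cc(O)cc(C)c1O | starting material
2 | all-cis-2,6-dimethylcyclohexane-1,4-diol (meso) | C[C@@H]1[C@H](O)[C@H](C)C[C@H](O)C1 | intermediate
3 | all-cis-4-[(tert-butyldimethylsilyl)oxy]-2,6-dimethylcyclohexan-1-ol | C[C@@H]1[C@H](O)[C@H](C)C[C@H](O[Si](C)(C)C(C)(C)C)C1 | intermediate
4 | all-cis-4-[(tert-butyldimethylsilyl)oxy]-2,6-dimethylcyclohexan-1-one (meso) | C[C@@H]1C(=O)[C@H](C)C[C@H](O[Si](C)(C)C(C)(C)C)C1 | intermediate
5 | lithium (4R,6S)-4-[(tert-butyldimethylsilyl)oxy]-2,6-dimethylcyclohex-1-en-1-olate | C[C@@H]1C([O-])=C(C)C[C@H](O[Si](C)(C)C(C)(C)C)C1.[Li+] | intermediate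
6 | (4R,6S)-4-[(tert-butyldimethylsilyl)oxy]-2,2,6-trimethylcyclohexan-1-one | C[C@@H]1C(=O)C(C)(C)C[C@H](O[Si](C)(C)C(C)(C)C)C1 | intermediate
7 | potassium (R)-4-[(tert-butyldimethylsilyl)oxy]-2,6,6-trimethylcyclohex-1-en-1-olate | CC1=C([O-])C(C)(C)C[C@H](O[Si](C)(C)C(C)(C)C)C1.[K+] | intermediate
8 | (R)-4-[(tert-butyldimethylsilyl)oxy]-2,6,6-trimethylcyclohex-1-en-1-yl trifluoromethanesulfonate | CC1=C(OS(=O)(=O)C(F)(F)F)C(C)(C)C[C@H](O[Si](C)(C)C(C)(C)C)C1 | intermediate
9 | (R)-4-hydroxy-2,6,6-trimethylcyclohex-1-en-1-yl trifluoromethanesulfonate | CC1=C(OS(=O)(=O)C(F)(F)F)C(C)(C)C[C@H](O)C1 | intermediate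
10 | crocetindial, all-E 2,6,11,15-tetramethylhexadeca-2,4,6,8,10,12,14-heptaenedial | O=C/C(C)=C/C=C/C(C)=C/C=C/C=C(C)/C=C/C=C(\C)C=O | starting material
11 | lithium all-E 1-diazo-3,7,12,16-tetramethyl-17-oxo-1-(trimethylsilyl)heptadeca-3,5,7,9,11,13,15-heptaen-2-olate (racemic at C2) | [Li+].[O-]C(C(=[N+]=[N-])[Si](C)(C)C)/C(C)=C/C=C/C(C)=C/C=C/C=C(C)/C=C/C=C(\C)C=O | intermediate
12 | all-E 2,6,11,15-tetramethylheptadeca-2,4,6,8,10,12,14-heptaen-16-ynal | C#C/C(C)=C/C=C/C(C)=C/C=C/C=C(C)/C=C/C=C(\C)C=O | intermediate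
13 | (3R)-3-hydroxy-7,8-didehydro-8'-apo-β-caroten-8'-al, all-E | CC1=C(C#C/C(C)=C/C=C/C(C)=C/C=C/C=C(C)/C=C/C=C(\C)C=O)C(C)(C)C[C@H](O)C1 | target

## Step count and risks

Total steps: 7. Longest linear sequence: 6 (steps 1, 2, 3, 4, 5, 7).

**Step 4 (desymmetrising methylation).** The risks are moderate ee and enolate equilibration or over-alkylation during C-methylation of a tetrasubstituted lithium enolate. The fallback sets out from 4 and comes back at 6. The same chiral amide is used under internal-quench conditions with TMSCl, which gives the isolable, enantioenriched (4R,6S)-4-[(tert-butyldimethylsilyl)oxy]-2,6-dimethyl-1-(trimethylsilyloxy)cyclohex-1-ene F1, whose ee can be measured. Its electron-rich double bond is cyclopropanated with Et2Zn/CH2I2 to give 4-[(tert-butyldimethylsilyl)oxy]-2,6-dimethyl-1-(trimethylsilyloxy)bicyclo[4.1.0]heptane F2. NaOH in aqueous methanol opens the cyclopropanol so that the cyclopropane CH2 becomes the second methyl, giving 6 without any free enolate being alkylated.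

**Step 6 (mono-homologation of the dialdehyde).** The risks are statistical mono/bis selectivity, poor low-temperature solubility of 10 and sensitivity of the polyene to the carbenoid sequence. The fallback sets out from 10 and comes back at 12. Ramirez mono-olefination (CBr4, PPh3, Zn, CH2Cl2, 0 °C) gives all-E 17,17-dibromo-2,6,11,15-tetramethylheptadeca-2,4,6,8,10,12,14,16-octaenal F3. The remaining aldehyde is masked in the flask as its lithium α-amino alkoxide with lithium N,N,N'-trimethylethylenediamide. n-BuLi (2.2 equiv, −78 °C) then performs the Corey–Fuchs rearrangement, and aqueous work-up releases 12.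

**Step 7 (coupling of the hindered triflate with the fragile ynal).** The risks are slow oxidative addition at the tetrasubstituted triflate, alkyne homocoupling and polyene degradation. The fallback sets out from 9 and comes back at 13 without using 12:

- Sonogashira coupling of 9 with the small, robust (E)-3-methylpent-2-en-4-yn-1-ol (can be heated) gives (1R)-4-[(3E)-5-hydroxy-3-methylpent-3-en-1-yn-1-yl]-3,5,5-trimethylcyclohex-3-en-1-ol F4.
- PPh3·HBr in MeOH converts only the primary allylic alcohol into the C15 phosphonium bromide F5.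
- Wittig reaction with excess 2,7-dimethylocta-2,4,6-trienedial (NaOMe, CH2Cl2), followed by thermal E-isomerisation, gives (3R)-3-hydroxy-7,8-didehydro-12'-apo-β-caroten-12'-al F6.
- A second Wittig reaction with [(E)-4,4-dimethoxy-3-methylbut-2-enyl]triphenylphosphonium chloride (NaOMe) gives the dimethyl acetal of the target F7.
- Dilute aqueous acid hydrolyses the acetal to 13.

## Further compounds

F1 | step 4 | (4R,6S)-4-[(tert-butyldimethylsilyl)oxy]-2,6-dimethyl-1-(trimethylsilyloxy)cyclohex-1-ene | C[C@@H]1C(O[Si](C)(C)C)=C(C)C[C@H](O[Si](C)(C)C(C)(C)C)C1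
F2 | step 4 | 4-[(tert-butyldimethylsilyl)oxy]-2,6-dimethyl-1-(trimethylsilyloxy)bicyclo[4.1.0]heptane (ring-fusion isomers; other centres as in F1) | C[C@@H]1C2(O[Si](C)(C)C)CC2(C)C[C@H](O[Si](C)(C)C(C)(C)C)C1
F3 | step 6 | all-E 17,17-dibromo-2,6,11,15-tetramethylheptadeca-2,4,6,8,10,12,14,16-octaenal | BrC(Br)=C/C(C)=C/C=C/C(C)=C/C=C/C=C(C)/C=C/C=C(\C)C=O
F4 | step 7 | (1R)-4-[(3E)-5-hydroxy-3-methylpent-3-en-1-yn-1-yl]-3,5,5-trimethylcyclohex-3-en-1-ol | CC1=C(C#C/C(C)=C/CO)C(C)(C)C[C@H](O)C1
F5 | step 7 | {(2E)-5-[(4R)-4-hydroxy-2,6,6-trimethylcyclohex-1-en-1-yl]-3-methylpent-2-en-4-yn-1-yl}triphenylphosphonium bromide | CC1=C(C#C/C(C)=C/C[P+](c2ccccc2)(c2ccccc2)c2ccccc2)C(C)(C)C[C@H](O)C1.[Br-]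
F6 | step 7 | (3R)-3-hydroxy-7,8-didehydro-12'-apo-β-caroten-12'-al, all-E | CC1=C(C#C/C(C)=C/C=C/C(C)=C/C=C/C=C(\C)C=O)C(C)(C)C[C@H](O)C1
F7 | step 7 | (3R)-3-hydroxy-7,8-didehydro-8'-apo-β-caroten-8'-al dimethyl acetal, all-E | CC1=C(C#C/C(C)=C/C=C/C(C)=C/C=C/C=C(C)/C=C/C=C(\C)C(OC)OC)C(C)(C)C[C@H](O)C1
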